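## Retrosynthetic overview

1. The two phenols are unmasked last (Si–O cleavage). The carbinol C–aryl bond is cut back to the cis aldehyde 15 and aryl Grignard reagent 3; the Felkin–Anh and 1,3-chelate models agree on the (S) carbinol.
2. Key disconnection: oxolane 15 ⇒ its isomer (4R)-4-[(Z)-3-arylprop-1-enyl]-1,3-dioxolane 12. SnCl4 should trigger a 2-oxonia-Cope/aldol (Prins–pinacol) cascade that makes C4–C5 first and then closes the oxolane through the C2–C3 bond. The dioxolane C4–C5 bond, which is absent from the target, is broken and its stereocentre is exchanged for C3 and C4.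
3. Enabling feature: the β-alkoxy carbonyl (aldol) array O1–C2H2–C3–C(exocyclic carbinol carbon) of the oxolane, with unsubstituted C2H2 and C5H2 on either side of O1 (both formaldehyde-level carbons) and a 3,4-cis relationship that is the imprint of a (Z)-alkene.
4. 12 comes from the chiral pool: (R)-solketal supplies oxolane O1, C2, C3 and the carbinol C–O (its stereocentre becomes the formyl carbon) by Swern oxidation, (Z)-selective Wittig reaction and acetonide-to-formaldehyde-acetal exchange. Both aryl units come from 5-bromo-2-methoxyphenol through the one Grignard reagent 3, which is prepared once and used twice.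
5. Ring order: the arenes are bought; a temporary 1,3-dioxolane is carried from solketal and re-made as the formaldehyde acetal (step 9); the oxolane, the only ring built for the target, is formed in step 10.

Key step: step 10

Remark: the oxolane is numbered O1, C2, C3 (carbinol-bearing), C4 (arylmethyl-bearing), C5; the target SMILES is read as 3,4-cis with (3S,4R) ring centres and an (S) carbinol; Ar = 4-methoxy-3-(triisopropylsilyloxy)phenyl.

## Route

Step 1
Reactants: 1 5-bromo-2-methoxyphenol
Product: 2 (5-bromo-2-methoxyphenoxy)triisopropylsilane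
Conditions: TIPSCl, imidazole, DMF, rt
Reagents that add atoms: triisopropylsilyl chloride, CC(C)[Si](Cl)(C(C)C)C(C)C
Why: Phenol silylation with a silyl chloride and imidazole; the triisopropylsilyl ether should survive Grignard formation, ylide chemistry, aqueous acetic acid and SnCl4 and is removed by fluoride at the end.

Step 2
Reactants: 2 (5-bromo-2-methoxyphenoxy)triisopropylsilane
Product: 3 [4-methoxy-3-(triisopropylsilyloxy)phenyl]magnesium bromide (titrated THF stock solution)
Conditions: Mg turnings, I2 (cat.), THF, 45 °C; titrated and kept under Ar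
Reagents that add atoms: magnesium, [Mg]
Why: Oxidative insertion of magnesium into the aryl C–Br bond (Grignard formation) should give a stable aryl Grignard solution that is prepared once on a scale covering both of its uses, in step 3 and in step 11.

Step 3
Reactants: 3 [4-methoxy-3-(triisopropylsilyloxy)phenyl]magnesium bromide
Product: 4 2-[4-methoxy-3-(triisopropylsilyloxy)phenyl]ethanol
Conditions: CuI (10 mol %), ethylene oxide, THF, −30 → 0 °C; H2O
Reagents that add atoms: ethylene oxide, C1CO1
Why: CuI-catalysed SN2 opening of ethylene oxide by the aryl Grignard reagent should give the two-carbon homologated primary alcohol.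

Step 4
Reactants: 4 2-[4-methoxy-3-(triisopropylsilyloxy)phenyl]ethanol
Product: 5 [5-(2-iodoethyl)-2-methoxyphenoxy]triisopropylsilane
Conditions: I2, PPh3, imidazole, CH2Cl2, 0 °C → rt
Reagents that add atoms: iodine, II
Why: Appel-type iodination of a primary alcohol (PPh3/I2/imidazole) proceeds by SN2 displacement of the alkoxyphosphonium ion under neutral conditions that leave the aryl silyl ether alone.

Step 5
Reactants: 5 [5-(2-iodoethyl)-2-methoxyphenoxy]triisopropylsilane
Product: 6 {2-[4-methoxy-3-(triisopropylsilyloxy)phenyl]ethyl}triphenylphosphonium iodide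
Conditions: PPh3, MeCN, reflux
Reagents that add atoms: triphenylphosphine, c1ccc(cc1)P(c1ccccc1)c1ccccc1
Why: SN2 quaternisation of triphenylphosphine by a primary iodide gives the Wittig salt.

Step 6
Reactants: 7 (R)-solketal ([(4R)-2,2-dimethyl-1,3-dioxolan-4-yl]methanol)
Product: 8 (4S)-2,2-dimethyl-1,3-dioxolane-4-carbaldehyde
Conditions: (COCl)2, DMSO, CH2Cl2, −78 °C; Et3N, −78 → 0 °C; used crude at once
Reagents that add atoms: none
Why: Swern oxidation should convert the primary alcohol into the configurationally labile α-alkoxy aldehyde at low temperature without epimerisation (the descriptor changes from R to S only through the priority rules).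

Step 7
Reactants: 6 {2-[4-methoxy-3-(triisopropylsilyloxy)phenyl]ethyl}triphenylphosphonium iodide; 8 (4S)-2,2-dimethyl-1,3-dioxolane-4-carbaldehyde
Product: 10 (4R)-4-[(1Z)-3-Ar-prop-1-enyl]-2,2-dimethyl-1,3-dioxolane, via ylide 9 (not isolated)
Conditions: KN(SiMe3)2, THF, −78 °C; then 8, −78 °C → rt
Reagents that add atoms: none
Why: Lithium-free Wittig olefination of a non-stabilised ylide with an α-alkoxy aldehyde should give the (Z)-alkene under kinetic control through the cis-oxaphosphetane, and the dioxolane stereocentre is not touched at −78 °C.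

Step 8
Reactants: 10 (4R)-4-[(1Z)-3-Ar-prop-1-enyl]-2,2-dimethyl-1,3-dioxolane
Product: 11 (2R,3Z)-5-[4-methoxy-3-(triisopropylsilyloxy)phenyl]pent-3-ene-1,2-diol
Conditions: AcOH/H2O (4:1), 40 °C
Reagents that add atoms: none
Why: Acid-catalysed hydrolysis of the isopropylidene acetal, which the aryl triisopropylsilyl ether and the skipped (Z)-alkene should tolerate.

Step 9
Reactants: 11 (2R,3Z)-5-[4-methoxy-3-(triisopropylsilyloxy)phenyl]pent-3-ene-1,2-diol
Product: 12 (4R)-4-[(1Z)-3-Ar-prop-1-enyl]-1,3-dioxolane
Conditions: CH2(OMe)2 (5 equiv), LiBr (cat.), TsOH·H2O (cat.), CH2Cl2, 4 Å molecular sieves, rt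
Reagents that add atoms: dimethoxymethane, COCOC
Why: Acid-catalysed transacetalisation with dimethoxymethane should close the five-membered formaldehyde acetal of the 1,2-diol without affecting the stereocentre or the alkene geometry.

Step 10
Reactants: 12 (4R)-4-[(1Z)-3-Ar-prop-1-enyl]-1,3-dioxolane
Product: 15 (3S,4R)-4-(Ar-methyl)oxolane-3-carbaldehyde, via oxocarbenium stannate 13 (not isolated), via enolate–oxocarbenium zwitterion 14 (not isolated)
Conditions: SnCl4 (2 equiv), CH2Cl2, −78 → −30 °C; cold pH 7 phosphate buffer; used without chromatography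
Reagents that add atoms: none
Why: SnCl4 should open the formaldehyde acetal at the allylic oxygen to the homoallylic oxocarbenium ion 13, which undergoes a chair 2-oxonia-Cope rearrangement (new C4–C5 bond) to the tin enolate/oxocarbenium ion 14, whose enolate carbon then closes onto the new oxocarbenium carbon (the C2–C3 bond) and releases SnCl4; a concerted Prins cyclisation/1,2-shift through the same chair leads to the same product. The closest known reaction type is the Lewis acid-promoted rearrangement of 4-alkenyl-1,3-dioxolanes to 3-acyltetrahydrofurans (Prins–pinacol or oxonia-Cope–aldol), applied here to a secondary allylic carbinol so that the acyl group is a formyl group. The oxolane is closed by a 5-(enolexo)-endo-trig aldol addition onto an oxocarbenium ion, the oxygen analogue of the Mannich step of the aza-Cope–Mannich reaction. C4 is set by 1,3-chirality transfer from the dioxolane carbinol carbon through the chair with the stannyloxy group equatorial, because the other chair would place it 1,3-diaxial to the arylmethyl group that the (Z)-alkene forces axial. C3 is set by suprafacial delivery of the oxocarbenium carbon to the enolate face it already lies over, so the (Z)-geometry is translated into the 3,4-cis relationship. The step needs cis selectivity against the more stable trans aldehyde, and this is secured by kinetic control at low temperature with a cold buffered quench.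

Step 11
Reactants: 3 [4-methoxy-3-(triisopropylsilyloxy)phenyl]magnesium bromide; 15 (3S,4R)-4-(Ar-methyl)oxolane-3-carbaldehyde
Product: 16 (S)-Ar-[(3S,4R)-4-(Ar-methyl)oxolan-3-yl]methanol
Conditions: 15 added to 3 (1.3 equiv), THF, −78 °C; H2O
Reagents that add atoms: none
Why: Grignard addition to an α-branched aldehyde, in which the Felkin–Anh model (attack anti to the more substituted C4 with the carbonyl oxygen near C2) and the 1,3-chelate model through the ring oxygen both lead to the (S) carbinol, and addition at −78 °C should outrun enolisation so that the cis relationship is kept.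

Step 12
Reactants: 16 (S)-Ar-[(3S,4R)-4-(Ar-methyl)oxolan-3-yl]methanol
Product: 17 (S)-(3-hydroxy-4-methoxyphenyl)-[(3S,4R)-4-[(3-hydroxy-4-methoxyphenyl)methyl]oxolan-3-yl]methanol
Conditions: Bu4NF, AcOH, THF, 0 °C
Reagents that add atoms: none
Why: Fluoride-mediated desilylation should cleave both aryl silyl ethers, and the benzylic alcohol is safe because it is meta to the liberated phenols (no quinone methide pathway) and no epimerisable centre remains.

## Compound list

1 | 5-bromo-2-methoxyphenol | COc1ccc(Br)cc1O | starting material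
2 | (5-bromo-2-methoxyphenoxy)triisopropylsilane | COc1ccc(Br)cc1O[Si](C(C)C)(C(C)C)C(C)C | intermediate
3 | [4-methoxy-3-(triisopropylsilyloxy)phenyl]magnesium bromide | COc1ccc([Mg]Br)cc1O[Si](C(C)C)(C(C)C)C(C)C | intermediate
4 | 2-[4-methoxy-3-(triisopropylsilyloxy)phenyl]ethanol | COc1ccc(CCO)cc1O[Si](C(C)C)(C(C)C)C(C)C | intermediate
5 | [5-(2-iodoethyl)-2-methoxyphenoxy]triisopropylsilane | COc1ccc(CCI)cc1O[Si](C(C)C)(C(C)C)C(C)C | intermediate
6 | {2-[4-methoxy-3-(triisopropylsilyloxy)phenyl]ethyl}triphenylphosphonium iodide | COc1ccc(CC[P+](c2ccccc2)(c2ccccc2)c2ccccc2)cc1O[Si](C(C)C)(C(C)C)C(C)C.[I-] | intermediate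
7 | (R)-solketal ([(4R)-2,2-dimethyl-1,3-dioxolan-4-yl]methanol) | OC[C@@H]1COC(C)(C)O1 | starting material
8 | (4S)-2,2-dimethyl-1,3-dioxolane-4-carbaldehyde | O=C[C@@H]1COC(C)(C)O1 | intermediate
9 | {2-[4-methoxy-3-(triisopropylsilyloxy)phenyl]ethylidene}triphenylphosphorane | COc1ccc(CC=P(c2ccccc2)(c2ccccc2)c2ccccc2)cc1O[Si](C(C)C)(C(C)C)C(C)C | intermediate
10 | (4R)-4-[(1Z)-3-[4-methoxy-3-(triisopropylsilyloxy)phenyl]prop-1-en-1-yl]-2,2-dimethyl-1,3-dioxolane | COc1ccc(C/C=C\[C@@H]2COC(C)(C)O2)cc1O[Si](C(C)C)(C(C)C)C(C)C | intermediate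
11 | (2R,3Z)-5-[4-methoxy-3-(triisopropylsilyloxy)phenyl]pent-3-ene-1,2-diol | COc1ccc(C/C=C\[C@@H](O)CO)cc1O[Si](C(C)C)(C(C)C)C(C)C | intermediate
12 | (4R)-4-[(1Z)-3-[4-methoxy-3-(triisopropylsilyloxy)phenyl]prop-1-en-1-yl]-1,3-dioxolane | COc1ccc(C/C=C\[C@@H]2COCO2)cc1O[Si](C(C)C)(C(C)C)C(C)C | intermediate
13 | ring-opened zwitterion: (2R,3Z)-1-(methylideneoxonio)-5-aryl-pent-3-en-2-yl oxide bound to SnCl4 | COc1ccc(C/C=C\[C@@H](O[Sn-](Cl)(Cl)(Cl)Cl)C[O+]=C)cc1O[Si](C(C)C)(C(C)C)C(C)C | intermediate
14 | SnCl4-bound (E)-enolate of (3R)-3-(arylmethyl)-4-(methylideneoxonio)butanal | COc1ccc(C[C@@H](C[O+]=C)/C=C/O[Sn-](Cl)(Cl)(Cl)Cl)cc1O[Si](C(C)C)(C(C)C)C(C)C | intermediate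
15 | (3S,4R)-4-{[4-methoxy-3-(triisopropylsilyloxy)phenyl]methyl}oxolane-3-carbaldehyde (3,4-cis) | COc1ccc(C[C@H]2COC[C@H]2C=O)cc1O[Si](C(C)C)(C(C)C)C(C)C | intermediate
16 | (S)-[4-methoxy-3-(triisopropylsilyloxy)phenyl]-[(3S,4R)-4-{[4-methoxy-3-(triisopropylsilyloxy)phenyl]methyl}oxolan-3-yl]methanol | COc1ccc(C[C@H]2COC[C@H]2[C@H](O)c2ccc(OC)c(O[Si](C(C)C)(C(C)C)C(C)C)c2)cc1O[Si](C(C)C)(C(C)C)C(C)C | intermediate
17 | (S)-(3-hydroxy-4-methoxyphenyl)-[(3S,4R)-4-[(3-hydroxy-4-methoxyphenyl)methyl]oxolan-3-yl]methanol | COc1ccc(C[C@H]2COC[C@H]2[C@H](O)c2ccc(OC)c(O)c2)cc1O | target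

## Step count and risks

Total step count: 12. Longest linear sequence: 11 steps (steps 1–5 and 7–12 from 5-bromo-2-methoxyphenol; step 6 lies on the solketal branch).

Steps most likely to fail:

**Step 10.** The process at risk is loss of the 3,4-cis relationship. This would happen if ring closure of 14 were slower than rotation about the C3–C4 bond, or if the SnCl4-bound aldehyde epimerised at C3 by enolisation or retro-aldol reopening. Sluggish ionisation of the unsubstituted acetal carbon would force higher temperatures and make this worse. C4 is not at risk, since it is fixed in the sigmatropic event. The fallback sets out from 12 and comes back at 15. The rearrangement is run for conversion only (SnCl4, CH2Cl2, −78 → 0 °C), which should give 15 mixed with its C3 epimer (3R,4R)-4-{[4-methoxy-3-(triisopropylsilyloxy)phenyl]methyl}oxolane-3-carbaldehyde F1. Both epimers converge on the enol acetate [(4R)-4-{[4-methoxy-3-(triisopropylsilyloxy)phenyl]methyl}oxolan-3-ylidene]methyl acetate F2 (Ac2O, Et3N, DMAP, CH2Cl2). Heterogeneous hydrogenation of its exocyclic alkene from the face opposite the C4 arylmethyl group (H2, Rh/Al2O3, EtOAc) should give the cis acetate [(3S,4R)-4-{[4-methoxy-3-(triisopropylsilyloxy)phenyl]methyl}oxolan-3-yl]methyl acetate F3. Treatment with i-Bu2AlH at −78 °C should free the cis alcohol [(3R,4R)-4-{[4-methoxy-3-(triisopropylsilyloxy)phenyl]methyl}oxolan-3-yl]methanol F4, and Dess–Martin oxidation buffered with NaHCO3 returns 15. C3 is then set by substrate-controlled hydrogenation, a known way to the less stable cis isomer, and not by the cascade.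

**Step 11.** The process at risk is poor or reversed facial selectivity in the aryl transfer to the aldehyde, together with base-induced epimerisation at C3 before addition. The fallback sets out from 16, taken as its mixture with the carbinol epimer, and comes back at 16. The mixture is oxidised with Dess–Martin periodinane (NaHCO3, CH2Cl2, 0 °C) to the ketone [4-methoxy-3-(triisopropylsilyloxy)phenyl]-[(3S,4R)-4-{[4-methoxy-3-(triisopropylsilyloxy)phenyl]methyl}oxolan-3-yl]methanone F5. The carbinol centre is then set by reagent-controlled hydride delivery with BH3·SMe2 and the appropriate 2-methyl-CBS-oxazaborolidine enantiomer (THF, −20 °C), which should give the (S) alcohol. Because hydride is now the incoming group, a substrate bias that favoured the wrong carbinol in the aryl addition should work in the right direction here, and a weak bias leaves the catalyst in control.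

**Step 7.** The process at risk is erosion of (Z)-selectivity in the Wittig reaction (stereochemical drift of the oxaphosphetane, or base-mediated migration of the skipped alkene), which would carry an (E)-alkene on to the trans oxolane. The fallback sets out from 8 and 3 and comes back at 10. Aldehyde 8 is homologated with dimethyl (1-diazo-2-oxopropyl)phosphonate (K2CO3, MeOH) to the alkyne (4R)-4-ethynyl-2,2-dimethyl-1,3-dioxolane F6. A portion of the Grignard solution 3 is quenched with paraformaldehyde to give [4-methoxy-3-(triisopropylsilyloxy)phenyl]methanol F7, which MsCl and Et3N should convert into the benzylic chloride [5-(chloromethyl)-2-methoxyphenoxy]triisopropylsilane F8. Coupling of F6 with F8 (PdCl2(MeCN)2, XPhos, Cs2CO3, THF, 65 °C) should give the internal alkyne (4R)-4-{3-[4-methoxy-3-(triisopropylsilyloxy)phenyl]prop-1-yn-1-yl}-2,2-dimethyl-1,3-dioxolane F9. Syn semihydrogenation (H2, Pd/CaCO3 poisoned with Pb(OAc)2, quinoline, EtOAc) then delivers 10 with the (Z)-geometry fixed by the mechanism.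

Further compounds

F1 | step 10 | (3R,4R)-4-{[4-methoxy-3-(triisopropylsilyloxy)phenyl]methyl}oxolane-3-carbaldehyde (3,4-trans) | COc1ccc(C[C@H]2COC[C@@H]2C=O)cc1O[Si](C(C)C)(C(C)C)C(C)C
F2 | step 10 | [(4R)-4-{[4-methoxy-3-(triisopropylsilyloxy)phenyl]methyl}oxolan-3-ylidene]methyl acetate (E/Z mixture) | COc1ccc(C[C@H]2COCC2=COC(C)=O)cc1O[Si](C(C)C)(C(C)C)C(C)C
F3 | step 10 | [(3S,4R)-4-{[4-methoxy-3-(triisopropylsilyloxy)phenyl]methyl}oxolan-3-yl]methyl acetate (3,4-cis) | COc1ccc(C[C@H]2COC[C@H]2COC(C)=O)cc1O[Si](C(C)C)(C(C)C)C(C)C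
F4 | step 10 | [(3R,4R)-4-{[4-methoxy-3-(triisopropylsilyloxy)phenyl]methyl}oxolan-3-yl]methanol (3,4-cis) | COc1ccc(C[C@H]2COC[C@H]2CO)cc1O[Si](C(C)C)(C(C)C)C(C)C
F5 | step 11 | [4-methoxy-3-(triisopropylsilyloxy)phenyl]-[(3S,4R)-4-{[4-methoxy-3-(triisopropylsilyloxy)phenyl]methyl}oxolan-3-yl]methanone | COc1ccc(C[C@H]2COC[C@H]2C(=O)c2ccc(OC)c(O[Si](C(C)C)(C(C)C)C(C)C)c2)cc1O[Si](C(C)C)(C(C)C)C(C)C
F6 | step 7 | (4R)-4-ethynyl-2,2-dimethyl-1,3-dioxolane | C#C[C@@H]1COC(C)(C)O1
F7 | step 7 | [4-methoxy-3-(triisopropylsilyloxy)phenyl]methanol | COc1ccc(CO)cc1O[Si](C(C)C)(C(C)C)C(C)C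
F8 | step 7 | [5-(chloromethyl)-2-methoxyphenoxy]triisopropylsilane | COc1ccc(CCl)cc1O[Si](C(C)C)(C(C)C)C(C)C
F9 | step 7 | (4R)-4-{3-[4-methoxy-3-(triisopropylsilyloxy)phenyl]prop-1-yn-1-yl}-2,2-dimethyl-1,3-dioxolane | COc1ccc(CC#C[C@@H]2COC(C)(C)O2)cc1O[Si](C(C)C)(C(C)C)C(C)C
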